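Start from the vessel: it is closed, and one substrate and one coupling partner make one target, so the smaller charge limits the target.

| flask | substrate | coupling partner | time |
|---|---|---|---|
| Wednesday's | 0.0800 M | 0.0880 M |  |
| Friday's | 0.0320 M | 0.0400 M |  |
| Sunday's | 0.160 M | 0.0880 M |  |
| Monday's | 0.0800 M | 0.180 M |  |
| Thursday's | 0.520 M | 0.0880 M | 72 min |

- Wednesday's run (time / min: [target] / M): 2.6: 0.0341; 7.8: 0.0504; 15: 0.0553; 24: 0.0600; 34: 0.0611; 45: 0.0629; 58: 0.0639; 72: 0.0645
- Friday's run (time / min: [target] / M): 2.6: 0.0048; 7.8: 0.0099; 15: 0.0139; 24: 0.0148; 34: 0.0170; 45: 0.0197; 58: 0.0193; 72: 0.0201
- Sunday's run (time / min: [target] / M): 2.6: 0.0530; 7.8: 0.0690; 15: 0.0749; 24: 0.0772; 34: 0.0787; 45: 0.0792; 58: 0.0795; 72: 0.0787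
- Monday's run (time / min: [target] / M): 2.6: 0.0673; 7.8: 0.0777; 15: 0.0774; 24: 0.0793; 34: 0.0806; 45: 0.0801; 58: 0.0797; 72: 0.0795

(scatter of a reading: 6 × 10⁻⁴ M)

- Overall: substrate + coupling partner -> target.
- Constant volume, constant temperature.
- "The second partner" is coupling partner.
- An order is taken over about fifteen percent of the charge, up and down.

1. apparent order in [coupling partner] of the starting rate, round the charge of the Wednesday's run (the rate where two percent of its substrate have turned into target)
2. apparent order in [substrate] of the starting rate, round the charge of the Wednesday's run (the rate where two percent of its substrate have turned into target) (one fixed amount of target, the same in the runs compared)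
3. the Friday's run starts with 0.0480 M less of substrate and of coupling partner than the Wednesday's run, and with no target. Compared where both hold the same amount of substrate, once fifteen percent of what the Friday's run was charged with has turned into target, is the Friday's run faster, slower or alike (within a tenth)?
4. target in the Thursday's run at 72 min, as a share of the substrate charged

First ask which charge holds the limit. In Monday's run substrate is the smaller charge, 0.0800 M against 0.180 M, and the last reading stands at 99.4% of it. In Sunday's run the coupling partner is smaller, 0.0880 M against 0.160 M, and the target flattens at about 0.0790 M. The limit passes from one charge to the other where the two charges cross.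

Thursday's run has 0.0880 M of partner against 0.520 M of substrate, so the partner is the limiting reagent, and the limit is 16.9%. Call this share, the smaller charge over the substrate charged, the cap.

Next ask whether 72 min is long enough for Thursday's run. Sunday's run has flattened by 34 min, and Thursday's substrate cannot fall below 0.432 M, more than Sunday's run started with. Take the time as long enough.

Last ask how far below the cap Thursday's run stops. By its readings, Sunday's run ends 10.2% short of its partner charge. My own reckoning assumes that this shortfall varies inversely with the mean substrate, and the ratio of Sunday's mean substrate to Thursday's is 0.253. Thursday's shortfall is then 2.58%, which gives 16.5% of the substrate, with no rate constant needed.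

The forecast gives 16.5%, orders of 2 in partner and 1 in substrate, and Friday's run faster. Its grounds for the orders read: “So the coupling partner is about second order and the substrate about first order.”

Thursday's run gives 16.5%, which is 97.6% of its cap; the orders are 2.0 and 1.0, and Friday's run is faster.

    substrate + 2 coupling partner → target + coupling partner (52.38 /M²/min)
    substrate + coupling partner + target → 2 target (16.02 /M²/min)
    2 coupling partner → lost reagent (0.5190 /M/min)

Thursday's run stops 0.40 percentage points below its cap, and the turning of coupling partner into lost reagent moves its share by a small amount. Friday's run has substrate as its smaller charge, so its cap is 100%, and its reading at 72 min stands at 62.8% of the substrate charged.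

The numbers in the tables are calculated for substances that don't exist, and the scatter is random.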